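## Retrosynthetic overview

1. The Z-styryl arm is attached last, by Suzuki coupling of an aryl chloride with a (Z)-alkenylboronate, so the cis-alkene never meets acid.
2. Both dihydrofuran rings are disconnected at O–C2: one BBr3 operation on an open-chain bis(1,2,2-triarylethanol) removes all O-protecting groups and closes both rings, setting C2 and C2′ trans to the existing C3 and C3′.
3. C3 (S) and C3′ (R) have opposite sense, so one catalyst cannot set both in a double reaction; each is set in its own dynamic kinetic resolution by transfer hydrogenation of an α,α-diaryl ketone, with antipodal Ru catalysts.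
4. The two racemic ketones come from a two-stage Friedel–Crafts reaction of an arylglyoxal with two arenes, and from a Pd ketone α-arylation.
5. Ring order: all five benzene rings are bought; the two dihydrobenzofuran rings form together in step 7; no ring is formed afterwards.

Assumption: tert-butyl(4-ethynylphenoxy)dimethylsilane is a catalogue compound (otherwise one silylation of 4-ethynylphenol); the sense of both dynamic kinetic resolutions is assigned by the Felkin–Anh model stated in steps 2 and 6 and is a prediction, not a precedent.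

## Route

Step 1
Reactants: 1 4-methoxyphenylglyoxal hydrate; 2 2-bromo-6-methoxyphenol; 3 1-chloro-3,5-dimethoxybenzene
Product: 5 rac-2-(3-bromo-4-hydroxy-5-methoxyphenyl)-2-(2-chloro-4,6-dimethoxyphenyl)-1-(4-methoxyphenyl)ethan-1-one, via keto alcohol 4 (not isolated)
Conditions: 2 (1.0 equiv), 1 (1.1 equiv), TfOH (2 mol %), HFIP, 0 °C to rt; then 3 (2.0 equiv), TfOH (10 mol %), rt
Reagents that add atoms: none
Why: Friedel–Crafts hydroxyalkylation of the phenol para to OH (both ortho positions are blocked) gives 4, whose benzylic OH ionises under acid to a cation with para-quinone-methide character that alkylates 3 mainly ortho to Cl and para to OMe (second Friedel–Crafts step; the minor isomer from attack between the two OMe groups is removed); the new CH is racemic and deliberately labile.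

Step 2
Reactants: 5 rac-triaryl ketone
Product: 6 (1S,2S)-2-(3-bromo-4-hydroxy-5-methoxyphenyl)-2-(2-chloro-4,6-dimethoxyphenyl)-1-(4-methoxyphenyl)ethan-1-ol
Conditions: RuCl[(S,S)-TsDPEN](p-cymene) (3 mol %), HCO2H/Et3N (5:2), DMF, 40 °C, argon
Reagents that add atoms: none
Why: Proposed new method: the CH between two aryl rings and the ketone epimerises through its enol in the amine–formate medium while the ruthenium hydride reduces the aryl ketone on one face (as with acetophenone, the (S,S) catalyst gives the (S)-carbinol) and, through a Felkin–Anh transition state with the di-ortho-substituted chlorodimethoxyphenyl ring as the large group, reduces only the (S)-epimer, which fixes the diaryl-methine centre (the later C3) as S; the closest known reaction is Noyori–Ikariya asymmetric transfer hydrogenation with dynamic kinetic resolution of α-substituted aryl ketones such as benzoins and 2-arylcycloalkanones.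

Step 3
Reactants: 6 (1S,2S)-alcohol
Product: 7 bis(tert-butyldimethylsilyl) ether of 6 (phenol O and carbinol O silylated; 1S,2S)
Conditions: TBSOTf (2.6 equiv), 2,6-lutidine (4 equiv), CH2Cl2, 0 °C to rt
Reagents that add atoms: tert-butyldimethylsilyl trifluoromethanesulfonate (TBSOTf), CC(C)(C)[Si](C)(C)OS(=O)(=O)C(F)(F)F
Why: Silyl triflate silylation of the hindered phenol and the benzylic alcohol protects both against the basic palladium step (phenoxide deactivation of the bromide, alkoxide oxidation) without touching either stereocentre.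

Step 4
Reactants: 8 3,5-dimethoxyphenylacetic acid; 9 anisole
Product: 11 2-(3,5-dimethoxyphenyl)-1-(4-methoxyphenyl)ethan-1-one, via mixed anhydride 10 (not isolated)
Conditions: (CF3CO)2O (1.5 equiv), H3PO4 (85 %, 10 mol %), anisole (3 equiv), 25 °C
Reagents that add atoms: none
Why: Friedel–Crafts acylation of anisole by the mixed trifluoroacetic anhydride occurs para to the methoxy group; no stereocentre is formed.

Step 5
Reactants: 7 bis-silyl ether aryl bromide; 11 deoxybenzoin
Product: 12 2-{2-(tert-butyldimethylsilyloxy)-5-[(1S,2S)-2-(tert-butyldimethylsilyloxy)-1-(2-chloro-4,6-dimethoxyphenyl)-2-(4-methoxyphenyl)ethyl]-3-methoxyphenyl}-2-(3,5-dimethoxyphenyl)-1-(4-methoxyphenyl)ethan-1-one (both epimers at the new CH)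
Conditions: Pd2(dba)3 (2.5 mol %), Xantphos (6 mol %), K3PO4 (3 equiv), toluene, 100 °C
Reagents that add atoms: none
Why: Palladium-catalysed ketone α-arylation (Buchwald–Hartwig type) joins the enolate of 11 to the aryl bromide in preference to the aryl chloride, which a bidentate arylphosphine–palladium catalyst does not activate at this temperature; the new CH forms as a labile epimer mixture that step 6 resolves, and the older centres are not acidic.

Step 6
Reactants: 12 ketone (epimer mixture)
Product: 13 (1R,2R)-2-{2-(tert-butyldimethylsilyloxy)-5-[(1S,2S)-2-(tert-butyldimethylsilyloxy)-1-(2-chloro-4,6-dimethoxyphenyl)-2-(4-methoxyphenyl)ethyl]-3-methoxyphenyl}-2-(3,5-dimethoxyphenyl)-1-(4-methoxyphenyl)ethan-1-ol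
Conditions: RuCl[(R,R)-TsDPEN](p-cymene) (3 mol %), HCO2H/Et3N (5:2), DMF, 40 °C, argon
Reagents that add atoms: none
Why: Proposed new method: the same dynamic kinetic resolution as in step 2 with the mirror-image catalyst gives the (R)-carbinol and, with the ortho-silyloxy ring as the Felkin–Anh large group, reduces only the (R)-epimer of the enolisable CH, so this diaryl-methine centre (the later C3′) is R, opposite to the first one as the target demands; the closest known reaction is Noyori–Ikariya transfer hydrogenation with dynamic kinetic resolution of α-aryl ketones.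

Step 7
Reactants: 13 open-chain bis(triarylethanol)
Product: 15 (2S,3S)-4-chloro-3-[(2R,3R)-3-(3,5-dihydroxyphenyl)-7-hydroxy-2-(4-hydroxyphenyl)-2,3-dihydro-1-benzofuran-5-yl]-2-(4-hydroxyphenyl)-2,3-dihydro-1-benzofuran-6-ol, via dibromide 14 (not isolated)
Conditions: BBr3 (16 equiv), CH2Cl2, −78 °C to rt; then aq. NaHCO3/EtOAc, rt, 1 h
Reagents that add atoms: none
Why: BBr3 cleaves the seven methyl ethers and both silyl ethers and turns the two benzylic C–O bonds into bromides (14); each bromide then ionises to a para-hydroxybenzyl cation that is captured 5-exo by the only ortho-phenol within reach (double cyclodehydrative etherification), and because this closure is reversible under acid both new O–CH(aryl) centres settle trans to the fixed diaryl-methine centres, giving 2S,3S in one ring and 2R,3R in the other.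

Step 8
Reactants: 16 tert-butyl(4-ethynylphenoxy)dimethylsilane
Product: 17 (Z)-tert-butyldimethyl{4-[2-(4,4,5,5-tetramethyl-1,3,2-dioxaborolan-2-yl)ethenyl]phenoxy}silane
Conditions: [Rh(cod)Cl]2 (1.5 mol %), P(i-Pr)3 (6 mol %), Et3N (1 equiv), pinacolborane (0.85 equiv), cyclohexane, rt
Reagents that add atoms: pinacolborane (HBpin), B1OC(C)(C)C(C)(C)O1
Why: Rhodium-catalysed trans-hydroboration of a terminal alkyne (through a rhodium vinylidene) puts boron on the terminal carbon cis to the aryl group and so sets the Z-alkene.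

Step 9
Reactants: 15 bis-dihydrobenzofuran aryl chloride; 17 (Z)-alkenylboronate
Product: 19 (2S,3S)-3-[(2R,3R)-3-(3,5-dihydroxyphenyl)-7-hydroxy-2-(4-hydroxyphenyl)-2,3-dihydro-1-benzofuran-5-yl]-2-(4-hydroxyphenyl)-4-[(Z)-2-(4-hydroxyphenyl)ethenyl]-2,3-dihydro-1-benzofuran-6-ol, via silyl ether 18 (not isolated)
Conditions: Pd(OAc)2 (5 mol %), SPhos (10 mol %), K3PO4 (8 equiv), 1,4-dioxane/H2O (4:1), 80 °C, degassed; then K2CO3, MeOH, rt
Reagents that add atoms: none
Why: Suzuki–Miyaura coupling of the hindered aryl chloride with a dialkylbiarylphosphine–palladium catalyst keeps the Z-geometry of the boronate and tolerates the free phenols as phenoxides, and the aryl silyl ether is then methanolysed in the same pot; no stereocentre is touched.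

## Compound list

1 | 4-methoxyphenylglyoxal hydrate | COc1ccc(cc1)C(=O)C(O)O | starting material
2 | 2-bromo-6-methoxyphenol | COc1cccc(Br)c1O | starting material
3 | 1-chloro-3,5-dimethoxybenzene | COc1cc(Cl)cc(OC)c1 | starting material
4 | rac-2-(3-bromo-4-hydroxy-5-methoxyphenyl)-2-hydroxy-1-(4-methoxyphenyl)ethan-1-one | COc1ccc(cc1)C(=O)C(O)c1cc(Br)c(O)c(OC)c1 | intermediate
5 | rac-2-(3-bromo-4-hydroxy-5-methoxyphenyl)-2-(2-chloro-4,6-dimethoxyphenyl)-1-(4-methoxyphenyl)ethan-1-one | COc1ccc(cc1)C(=O)C(c1cc(Br)c(O)c(OC)c1)c1c(Cl)cc(OC)cc1OC | intermediate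
6 | (1S,2S)-2-(3-bromo-4-hydroxy-5-methoxyphenyl)-2-(2-chloro-4,6-dimethoxyphenyl)-1-(4-methoxyphenyl)ethan-1-ol | COc1ccc(cc1)[C@@H](O)[C@@H](c1cc(Br)c(O)c(OC)c1)c1c(Cl)cc(OC)cc1OC | intermediate
7 | bis(tert-butyldimethylsilyl) ether of 6 (1S,2S) | COc1ccc(cc1)[C@@H](O[Si](C)(C)C(C)(C)C)[C@@H](c1cc(Br)c(O[Si](C)(C)C(C)(C)C)c(OC)c1)c1c(Cl)cc(OC)cc1OC | intermediate
8 | 3,5-dimethoxyphenylacetic acid | COc1cc(CC(=O)O)cc(OC)c1 | starting material
9 | anisole | COc1ccccc1 | starting material
10 | (3,5-dimethoxyphenyl)acetic trifluoroacetic anhydride | COc1cc(CC(=O)OC(=O)C(F)(F)F)cc(OC)c1 | intermediate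
11 | 2-(3,5-dimethoxyphenyl)-1-(4-methoxyphenyl)ethan-1-one | COc1ccc(cc1)C(=O)Cc1cc(OC)cc(OC)c1 | intermediate
12 | α,α-diaryl ketone from 7 and 11 (older centres 1S,2S; both epimers at the new CH) | COc1ccc(cc1)[C@@H](O[Si](C)(C)C(C)(C)C)[C@@H](c1cc(C(C(=O)c2ccc(OC)cc2)c2cc(OC)cc(OC)c2)c(O[Si](C)(C)C(C)(C)C)c(OC)c1)c1c(Cl)cc(OC)cc1OC | intermediate
13 | (1R,2R)-carbinol from 12 (older centres 1S,2S) | COc1ccc(cc1)[C@@H](O[Si](C)(C)C(C)(C)C)[C@@H](c1cc([C@H]([C@@H](O)c2ccc(OC)cc2)c2cc(OC)cc(OC)c2)c(O[Si](C)(C)C(C)(C)C)c(OC)c1)c1c(Cl)cc(OC)cc1OC | intermediate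
14 | 3-[(1R)-2-bromo-1-(3,5-dihydroxyphenyl)-2-(4-hydroxyphenyl)ethyl]-5-[(1S)-2-bromo-1-(2-chloro-4,6-dihydroxyphenyl)-2-(4-hydroxyphenyl)ethyl]benzene-1,2-diol (C–Br epimers) | Oc1ccc(cc1)C(Br)[C@@H](c1cc([C@H](C(Br)c2ccc(O)cc2)c2cc(O)cc(O)c2)c(O)c(O)c1)c1c(Cl)cc(O)cc1O | intermediate
15 | (2S,3S)-4-chloro-3-[(2R,3R)-3-(3,5-dihydroxyphenyl)-7-hydroxy-2-(4-hydroxyphenyl)-2,3-dihydro-1-benzofuran-5-yl]-2-(4-hydroxyphenyl)-2,3-dihydro-1-benzofuran-6-ol | Clc1cc(O)cc2c1[C@H](c1cc(O)c3c(c1)[C@@H](c1cc(O)cc(O)c1)[C@H](c1ccc(O)cc1)O3)[C@@H](c1ccc(O)cc1)O2 | intermediate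
16 | tert-butyl(4-ethynylphenoxy)dimethylsilane | C#Cc1ccc(O[Si](C)(C)C(C)(C)C)cc1 | starting material
17 | (Z)-tert-butyldimethyl{4-[2-(4,4,5,5-tetramethyl-1,3,2-dioxaborolan-2-yl)ethenyl]phenoxy}silane | CC1(C)OB(/C=C\c2ccc(O[Si](C)(C)C(C)(C)C)cc2)OC1(C)C | intermediate
18 | tert-butyldimethylsilyl ether of 19 at the stilbene phenol (2S,3S,2′R,3′R, Z) | CC(C)(C)[Si](C)(C)Oc1ccc(/C=C\c2cc(O)cc3c2[C@H](c2cc(O)c4c(c2)[C@@H](c2cc(O)cc(O)c2)[C@H](c2ccc(O)cc2)O4)[C@@H](c2ccc(O)cc2)O3)cc1 | intermediate
19 | (2S,3S)-3-[(2R,3R)-3-(3,5-dihydroxyphenyl)-7-hydroxy-2-(4-hydroxyphenyl)-2,3-dihydro-1-benzofuran-5-yl]-2-(4-hydroxyphenyl)-4-[(Z)-2-(4-hydroxyphenyl)ethenyl]-2,3-dihydro-1-benzofuran-6-ol | Oc1ccc(/C=C\c2cc(O)cc3c2[C@H](c2cc(O)c4c(c2)[C@@H](c2cc(O)cc(O)c2)[C@H](c2ccc(O)cc2)O4)[C@@H](c2ccc(O)cc2)O3)cc1 | target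

## Summary and risks

Total step count: 9. Longest linear sequence: 7 (steps 1, 2, 3, 5, 6, 7, 9).

Steps most likely to fail:

**Step 7 (one-pot BBr3 deprotection and double ring closure).** Nine O-groups must be cleaved while two benzylic cations are generated; a 1,2-aryl or hydride shift, or intermolecular Friedel–Crafts alkylation, could compete before the phenols are free. The fallback sets out from 13 and separates deprotection from ring closure. TBAF in THF removes both silyl groups to give the phenol diol F1. Sodium ethanethiolate in DMF at 130 °C then cleaves the seven methyl ethers under basic, cation-free conditions to give the octaphenol diol F2. Catalytic p-TsOH in MeCN at rt closes both rings by Brønsted-acid cyclodehydration, and the route is rejoined at 15.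

**Step 2 (first dynamic kinetic resolution).** α,α-Diaryl ketones are not an established substrate class for this reduction, the ketone is hindered, and the predicted sense rests on a model; step 6 repeats the method. The fallback sets out from 5 and replaces asymmetric catalysis by resolution. NaBH4 in MeOH gives the alcohol as all four stereoisomers, stereoisomer mixture F3. Preparative chiral SFC isolates 6, where the route is rejoined, and the unwanted isomers are returned to 5 with MnO2 and recycled.

**Step 9 (Suzuki coupling on the unprotected, hindered aryl chloride).** The Z-boronate may isomerise or protodeboronate before the slow oxidative addition, and the phenoxide-rich substrate is air-sensitive. The fallback sets out from 15 and builds the alkene by alkyne semi-reduction. Copper-free Sonogashira coupling with alkyne 16 (Pd(OAc)2, XPhos, Cs2CO3, MeCN, 80 °C) gives the diarylalkyne F4. Semi-hydrogenation over Pd/CaCO3 poisoned with Pb(OAc)2 and quinoline (H2, EtOAc) then gives the Z-alkene, rejoining the route at 18, which is methanolysed to 19 as in step 9.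

Further compounds
F1 | step 7 | 13 without its two silyl groups (phenol and both carbinols free; 1S,2S and 1R,2R) | COc1ccc(cc1)[C@@H](O)[C@@H](c1cc([C@H]([C@@H](O)c2ccc(OC)cc2)c2cc(OC)cc(OC)c2)c(O)c(OC)c1)c1c(Cl)cc(OC)cc1OC
F2 | step 7 | octaphenol diol (F1 with all seven methyl ethers cleaved) | Oc1ccc(cc1)[C@@H](O)[C@@H](c1cc([C@H]([C@@H](O)c2ccc(O)cc2)c2cc(O)cc(O)c2)c(O)c(O)c1)c1c(Cl)cc(O)cc1O
F3 | step 2 | 2-(3-bromo-4-hydroxy-5-methoxyphenyl)-2-(2-chloro-4,6-dimethoxyphenyl)-1-(4-methoxyphenyl)ethan-1-ol as all four stereoisomers | COc1ccc(cc1)C(O)C(c1cc(Br)c(O)c(OC)c1)c1c(Cl)cc(OC)cc1OC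
F4 | step 9 | diarylalkyne: 15 with Cl replaced by 2-[4-(tert-butyldimethylsilyloxy)phenyl]ethynyl | CC(C)(C)[Si](C)(C)Oc1ccc(cc1)C#Cc1cc(O)cc2c1[C@H](c1cc(O)c3c(c1)[C@@H](c1cc(O)cc(O)c1)[C@H](c1ccc(O)cc1)O3)[C@@H](c1ccc(O)cc1)O2
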